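**Retrosynthetic overview**
1. 16 ⇒ 9 + 13 + one CH2. The methylene bridge is cut last: Mannich base 14 gives enone methide 15, which arene 13 traps.
2. 9 ⇒ 8 by crotyl-to-prenyl cross-metathesis. 8 ⇒ enol lactone 6 by lactone-to-carbocycle acyl transfer (6 → 7 → 8), which bonds lactone C2 to the side-chain CH2.
3. 6 ⇒ pyronyl ether 5 by a [3,3] Claisen rearrangement. This forms the C(quaternary)–CH2 bond and passes the C–O stereocentre of (S)-but-3-en-2-ol 4, inverted in the Mitsunobu step, to the quaternary carbon.
4. 5 ⇒ 3 + 4. 3 ⇒ 1 + 2. 13 ⇒ phloroglucinol 10 + hexanoyl chloride 11, then para-O-methylation.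
5. Ring order: the pyrone ring is bought and recast into the carbocycle in step 3, the aromatic ring is bought, and the two rings are joined in step 7.

Assumption: β-triketones are drawn in the enol tautomer of the target SMILES, and 1, 2 and both enantiomers of but-3-en-2-ol are taken as catalogue compounds.

**Step 1**
Reactants: 1 4-hydroxy-3,6-dimethyl-2H-pyran-2-one; 2 N-methoxy-N-methylbutanamide
Product: 3 4-hydroxy-3-methyl-6-(2-oxopentyl)-2H-pyran-2-one
Conditions: LiN(iPr)2 (2.2 equiv, commercial solution), THF, −78 to 0 °C; 2 (1.1 equiv), −78 to −20 °C; 1 M HCl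
Reagents that add atoms: none
Why: The O,C-dianion reacts at its most basic site, the vinylogous C6-methyl carbanion, and the chelated tetrahedral adduct of this Weinreb ketone synthesis survives until the quench, so the more acidic product cannot consume the dianion (no stereocentre involved).

**Step 2**
Reactants: 3 4-hydroxy-3-methyl-6-(2-oxopentyl)-2H-pyran-2-one; 4 (S)-but-3-en-2-ol
Product: 5 4-{[(2R)-but-3-en-2-yl]oxy}-3-methyl-6-(2-oxopentyl)-2H-pyran-2-one
Conditions: PPh3 (1.1 equiv), DIAD (1.1 equiv), THF, 0 °C to rt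
Reagents that add atoms: none
Why: In this Mitsunobu etherification only the vinylogous-acid 4-OH (pKa about 5) is engaged, and it displaces the alkoxyphosphonium group of 4 by SN2 with inversion, so the purchased (S)-carbinol becomes the (R)-ether.

**Step 3**
Reactants: 5 4-{[(2R)-but-3-en-2-yl]oxy}-3-methyl-6-(2-oxopentyl)-2H-pyran-2-one
Product: 8 (4R)-2-butanoyl-4-[(2E)-but-2-en-1-yl]-3,5-dihydroxy-4-methylcyclohexa-2,5-dien-1-one, via Claisen lactone 6 (not isolated), via triketo ester 7 (not isolated)
Conditions: PhMe, 130 °C, sealed tube, 8 h; then rt, NaOMe (3 equiv), MeOH, 50 °C, 3 h; 1 M HCl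
Reagents that add atoms: none
Why: The thermal [3,3] Claisen rearrangement can only reach C3, because C3=C4 is the only C=C attached to the ether oxygen, and its chair transition state with the carbinol methyl equatorial (the axial position clashes with ring C5) converts the (R)-C–O stereocentre into the (R)-quaternary carbon and an E-alkene; methoxide then opens the non-enolisable enol lactone and the doubly activated CH2 closes onto the ester (Dieckmann-type Claisen condensation), so lactone C2 becomes the carbonyl next to the butanoyl carbon and the stereocentre is untouched.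

**Step 4**
Reactants: 8 (4R)-2-butanoyl-4-[(2E)-but-2-en-1-yl]-3,5-dihydroxy-4-methylcyclohexa-2,5-dien-1-one
Product: 9 (4R)-2-butanoyl-3,5-dihydroxy-4-methyl-4-(3-methylbut-2-en-1-yl)cyclohexa-2,5-dien-1-one
Conditions: second-generation Grubbs catalyst RuCl2(=CHPh)(PCy3)(H2IMes) (5 mol %), 2-methylbut-2-ene/CH2Cl2 1:1, 40 °C, sealed tube
Reagents that add atoms: 2-methylbut-2-ene, CC=C(C)C
Why: In this olefin cross-metathesis the unhindered crotyl alkene exchanges its ethylidene end for the isopropylidene of the excess alkene, any Z-crotyl isomer converges on the same prenyl group, and the quaternary stereocentre is a spectator.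

**Step 5**
Reactants: 10 phloroglucinol; 11 hexanoyl chloride
Product: 12 1-(2,4,6-trihydroxyphenyl)hexan-1-one
Conditions: AlCl3 (3.5 equiv), PhNO2/CH2Cl2, 0 to 45 °C; ice/HCl
Reagents that add atoms: none
Why: This Friedel–Crafts acylation of the threefold-symmetric arene has one possible regiochemistry and stops at the mono-ketone because the chelated aryl ketone–AlCl3 complex deactivates the ring.

**Step 6**
Reactants: 12 1-(2,4,6-trihydroxyphenyl)hexan-1-one
Product: 13 1-(2,6-dihydroxy-4-methoxyphenyl)hexan-1-one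
Conditions: Me2SO4 (1.0 equiv), K2CO3 (1.05 equiv), acetone, rt to 40 °C
Reagents that add atoms: dimethyl sulfate, COS(=O)(=O)OC
Why: In this Williamson-type O-methylation the two ortho OH groups are hydrogen-bonded to the ketone, so one equivalent of reagent takes the free and most acidic para OH.

**Step 7**
Reactants: 9 (4R)-2-butanoyl-3,5-dihydroxy-4-methyl-4-(3-methylbut-2-en-1-yl)cyclohexa-2,5-dien-1-one; 13 1-(2,6-dihydroxy-4-methoxyphenyl)hexan-1-one
Product: 16 elaphopilosin B, via Mannich base 14 (not isolated), via enone methide 15 (not isolated)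
Conditions: CH2(NMe2)2 (1.05 equiv), CH2Cl2, 0 °C to rt, 1 h; evaporate; 13 (1.5 equiv), 1,4-dioxane, 80 °C, N2 sweep, 4 h; 0.5 M HCl wash
Reagents that add atoms: N,N,N',N'-tetramethylmethanediamine, CN(C)CN(C)C
Why: In this Mannich reaction followed by amine elimination and Michael-type Friedel–Crafts addition, the acidic enol 9 has a single free nucleophilic carbon and is fully aminomethylated before 13 is added, heat expels Me2NH to give methide 15, and either of the two equivalent electron-rich CH positions of 13 adds to it without touching the stereocentre.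

**Compound list**
1 | 4-hydroxy-3,6-dimethyl-2H-pyran-2-one | CC1=CC(O)=C(C)C(=O)O1 | starting material
2 | N-methoxy-N-methylbutanamide | CCCC(=O)N(C)OC | starting material
3 | 4-hydroxy-3-methyl-6-(2-oxopentyl)-2H-pyran-2-one | CCCC(=O)CC1=CC(O)=C(C)C(=O)O1 | intermediate
4 | (S)-but-3-en-2-ol | C[C@H](O)C=C | starting material
5 | 4-{[(2R)-but-3-en-2-yl]oxy}-3-methyl-6-(2-oxopentyl)-2H-pyran-2-one | CCCC(=O)CC1=CC(O[C@H](C)C=C)=C(C)C(=O)O1 | intermediate
6 | (3R)-3-[(2E)-but-2-en-1-yl]-3-methyl-6-(2-oxopentyl)-2H-pyran-2,4(3H)-dione | CCCC(=O)CC1=CC(=O)[C@@](C)(C/C=C/C)C(=O)O1 | intermediate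
7 | methyl (2R)-2-[(2E)-but-2-en-1-yl]-2-methyl-3,5,7-trioxodecanoate | CCCC(=O)CC(=O)CC(=O)[C@@](C)(C/C=C/C)C(=O)OC | intermediate
8 | (4R)-2-butanoyl-4-[(2E)-but-2-en-1-yl]-3,5-dihydroxy-4-methylcyclohexa-2,5-dien-1-one | O=C1C=C(O)[C@@](C)(C/C=C/C)C(O)=C1C(=O)CCC | intermediate
9 | (4R)-2-butanoyl-3,5-dihydroxy-4-methyl-4-(3-methylbut-2-en-1-yl)cyclohexa-2,5-dien-1-one | O=C1C=C(O)[C@@](C)(CC=C(C)C)C(O)=C1C(=O)CCC | intermediate
10 | phloroglucinol (benzene-1,3,5-triol) | Oc1cc(O)cc(O)c1 | starting material
11 | hexanoyl chloride | CCCCCC(=O)Cl | starting material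
12 | 1-(2,4,6-trihydroxyphenyl)hexan-1-one | CCCCCC(=O)c1c(O)cc(O)cc1O | intermediate
13 | 1-(2,6-dihydroxy-4-methoxyphenyl)hexan-1-one | CCCCCC(=O)c1c(O)cc(OC)cc1O | intermediate
14 | (4R)-2-butanoyl-6-[(dimethylamino)methyl]-3,5-dihydroxy-4-methyl-4-(3-methylbut-2-en-1-yl)cyclohexa-2,5-dien-1-one | CN(C)CC1=C(O)[C@@](C)(CC=C(C)C)C(O)=C(C(=O)CCC)C1=O | intermediate
15 | (4S)-2-butanoyl-3-hydroxy-4-methyl-6-methylidene-4-(3-methylbut-2-en-1-yl)cyclohex-2-ene-1,5-dione (same spatial arrangement, descriptor changes by CIP rank only) | C=C1C(=O)[C@@](C)(CC=C(C)C)C(O)=C(C(=O)CCC)C1=O | intermediate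
16 | elaphopilosin B, (4R)-2-butanoyl-6-[(3-hexanoyl-2,4-dihydroxy-6-methoxyphenyl)methyl]-3,5-dihydroxy-4-methyl-4-(3-methylbut-2-en-1-yl)cyclohexa-2,5-dien-1-one | CCCCCC(=O)c1c(O)cc(OC)c(CC2=C(O)[C@@](C)(CC=C(C)C)C(O)=C(C(=O)CCC)C2=O)c1O | target

**Total step count:** 7. **Longest linear sequence:** 5 (steps 1, 2, 3, 4, 7).

**Three steps most likely to fail**

Step 2 (Mitsunobu etherification). The risks are alkylation at the lactone oxygen, SN2' attack giving the achiral crotyl ether, and partial loss of configuration. The fallback sets out from 1 and comes back at 5.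
- It makes the ether bond at the pyrone carbon instead of the carbinol carbon.
- 1 is brominated with PBr3 in DMF to 4-bromo-3,6-dimethyl-2H-pyran-2-one F1.
- The sodium alkoxide of commercial (R)-but-3-en-2-ol (C[C@@H](O)C=C; NaH, THF, 0 °C) replaces bromide by addition–elimination at C4.
- The carbinol C–O bond is never broken, so configuration is retained and SN2' cannot occur. The product is 4-{[(2R)-but-3-en-2-yl]oxy}-3,6-dimethyl-2H-pyran-2-one F2.
- LiN(SiMe3)2 (THF, −78 °C) then deprotonates the 6-methyl group, and acylation with 2 gives 5. This also bypasses the dianion of step 1.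

Step 3 (Claisen rearrangement and ring recasting). The risks are a sluggish rearrangement onto the tetrasubstituted C3 and leakage through boat or axial-methyl transition states, which lowers the enantiomeric ratio after step 4. The fallback sets out from 4 and comes back at 7, which NaOMe closes to 8 as before.
- It moves the [3,3] event to an acyclic ketene acetal that rearranges below 60 °C.
- 4 is esterified with monomethyl methylmalonate under Mitsunobu conditions (inversion) to 1-[(2R)-but-3-en-2-yl] 3-methyl 2-methylpropanedioate F3.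
- LiN(SiMe3)2 and Me3SiCl (THF, −78 to 50 °C) give the chelation-defined silyl ketene acetal with OSiMe3 cis to CO2Me F4.
- Its enol geometry matches that of the pyrone, and it undergoes Ireland–Claisen rearrangement through the same chair to the trimethylsilyl ester F5.
- Aqueous work-up gives (2R,4E)-2-(methoxycarbonyl)-2-methylhex-4-enoic acid F6.
- 1-Chloro-N,N,2-trimethylprop-1-en-1-amine converts it to methyl (2S,4E)-2-(chlorocarbonyl)-2-methylhex-4-enoate F7.
- The terminal carbon of the heptane-2,4-dione dianion (NaH then n-BuLi, 2 equiv, THF, −78 °C) attacks the acid chloride to give 7.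

Step 7 (methylene bridging). The risks are retro-Mannich scrambling to the homodimer of 9, double alkylation of 13, and base-induced exchange of the bridge. The fallback sets out from 13 and comes back at 16.
- It reverses the roles of the two rings.
- 13 (in slight excess) is aminomethylated with aqueous HCHO and Me2NH in EtOH, and 1-{3-[(dimethylamino)methyl]-2,6-dihydroxy-4-methoxyphenyl}hexan-1-one F8 is isolated.
- F8 is heated with one equivalent of 9 in toluene at 90 °C. The acidic enol protonates the amine, and loss of Me2NH gives the ortho-quinone methide F9.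
- The enolate of 9 has only one free carbon and adds to F9 to give 16.
- No formaldehyde equivalent ever meets free 9, so its homodimer cannot form.

**Further compounds**
F1 | step 2 | 4-bromo-3,6-dimethyl-2H-pyran-2-one | CC1=CC(Br)=C(C)C(=O)O1
F2 | step 2 | 4-{[(2R)-but-3-en-2-yl]oxy}-3,6-dimethyl-2H-pyran-2-one | CC1=CC(O[C@H](C)C=C)=C(C)C(=O)O1
F3 | step 3 | 1-[(2R)-but-3-en-2-yl] 3-methyl 2-methylpropanedioate (epimers at C2) | COC(=O)C(C)C(=O)O[C@H](C)C=C
F4 | step 3 | silyl ketene acetal of F3, OSiMe3 cis to CO2Me | COC(=O)/C(C)=C(\O[Si](C)(C)C)O[C@H](C)C=C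
F5 | step 3 | trimethylsilyl ester of F6 | C[Si](C)(C)OC(=O)[C@@](C)(C/C=C/C)C(=O)OC
F6 | step 3 | (2R,4E)-2-(methoxycarbonyl)-2-methylhex-4-enoic acid | OC(=O)[C@@](C)(C/C=C/C)C(=O)OC
F7 | step 3 | methyl (2S,4E)-2-(chlorocarbonyl)-2-methylhex-4-enoate | ClC(=O)[C@@](C)(C/C=C/C)C(=O)OC
F8 | step 7 | 1-{3-[(dimethylamino)methyl]-2,6-dihydroxy-4-methoxyphenyl}hexan-1-one | CCCCCC(=O)c1c(O)cc(OC)c(CN(C)C)c1O
F9 | step 7 | 2-hexanoyl-3-hydroxy-5-methoxy-6-methylidenecyclohexa-2,4-dien-1-one | C=C1C(=O)C(C(=O)CCCCC)=C(O)C=C1OC
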